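**Plan**
Numbering: lactone O1, C2(=O), C3, C4, C5; exocyclic CH is C6 and carries catechol ring A; benzylic CH2 is C7 and carries guaiacyl ring B.
- Retrosynthesis: unmask the phenols; open the lactone to a C2 allylic alcohol and a C5 alcohol; cut C4–C5 back to a C4–B bond; cut C3–C4 and C7–ring B in one operation; cut C3=C6 back to the ring A aldehyde.
- Enabling feature: C4 and C7 are neighbouring sp3 carbons, C4 holding the C3 alkenyl arm and C7 holding ring B. A vinylboron unit acquires exactly this pattern when an alkenyl group shifts from boron to its inner carbon while an aryl group adds to its outer carbon; the boron left on C4 later brings in C5.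
- Forward: ring A aldehyde to the (E)-α-bromoacrylate and the silylated 2-bromoallyl alcohol; ring B triflate from vanillin; three-component union with vinylboronic pinacol ester; CH2 insertion and oxidation; the lactone, the only ring formed, closes late by oxidative lactonisation; MOM removal last.
- Stereochemistry: the alkene geometry (ring A cis to C2) comes from the bromo-olefination and is retained through Br–Li exchange and the boron-to-carbon shift. C4 (S) is set by the chiral bisphosphine on palladium and carried through the stereoretentive CH2 insertion.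

Key step: step 8

Assumption: methyl bis(2,2,2-trifluoroethyl) bromophosphonoacetate (step 2) is a known reagent, made by bromination of the commercial Still–Gennari phosphonate, and is taken as available.
Assumption: the (Rp,Rp) antipode of the MandyPhos ligand is taken, from recollection of the reported sense of induction, to be the one that gives S at C4; this is to be confirmed on the first run by oxidising a sample of 14 and analysing its Mosher ester, and the mirror-image ligand is equally available.

**Step 1**
Reactants: 1 5-hydroxyvanillin (3,4-dihydroxy-5-methoxybenzaldehyde)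
Product: 2 3-methoxy-4,5-bis(methoxymethoxy)benzaldehyde
Conditions: MOMCl (3 equiv), i-Pr2NEt (4 equiv), CH2Cl2, 0 °C to rt
Reagents that add atoms: chloromethyl methyl ether, COCCl
Why: O-alkylation of both catechol hydroxyls (MOM protection) should proceed cleanly with an amine base, and the aldehyde is inert to it.

**Step 2**
Reactants: 2 3-methoxy-4,5-bis(methoxymethoxy)benzaldehyde
Product: 3 methyl (E)-2-bromo-3-[3-methoxy-4,5-bis(methoxymethoxy)phenyl]prop-2-enoate (ring A cis to the ester)
Conditions: methyl bis(2,2,2-trifluoroethyl) bromophosphonoacetate (1.2 equiv), KOt-Bu (1.2 equiv), 18-crown-6 (2 equiv), THF, −78 °C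
Reagents that add atoms: methyl 2-[bis(2,2,2-trifluoroethoxy)phosphoryl]-2-bromoacetate, COC(=O)C(Br)P(=O)(OCC(F)(F)F)OCC(F)(F)F
Why: In this Horner–Wadsworth–Emmons olefination of the Still–Gennari type, the electron-poor phosphonate eliminates fast from the kinetic adduct and places the aldehyde substituent cis to the ester, which with bromine on the α-carbon is the E bromoacrylate.

**Step 3**
Reactants: 3 methyl (E)-2-bromo-3-[3-methoxy-4,5-bis(methoxymethoxy)phenyl]prop-2-enoate
Product: 4 (E)-2-bromo-3-[3-methoxy-4,5-bis(methoxymethoxy)phenyl]prop-2-en-1-ol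
Conditions: i-Bu2AlH (2.5 equiv), CH2Cl2, −78 °C; aqueous potassium sodium tartrate (KNaC4H4O6) work-up
Reagents that add atoms: none
Why: 1,2-Reduction of an α-bromo enoate by i-Bu2AlH should stop at the allylic alcohol and leave the vinyl bromide, the alkene geometry and the MOM acetals untouched.

**Step 4**
Reactants: 4 (E)-2-bromo-3-[3-methoxy-4,5-bis(methoxymethoxy)phenyl]prop-2-en-1-ol
Product: 5 (E)-{[2-bromo-3-[3-methoxy-4,5-bis(methoxymethoxy)phenyl]prop-2-en-1-yl]oxy}(tert-butyl)dimethylsilane
Conditions: TBSCl (1.2 equiv), imidazole (2 equiv), DMF, rt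
Reagents that add atoms: tert-butyldimethylsilyl chloride, CC(C)(C)[Si](C)(C)Cl
Why: Standard silylation of a primary allylic alcohol gives a group that tolerates organolithium, palladium and peroxide steps and is later removed by fluoride without touching the MOM ethers.

**Step 5**
Reactants: 6 vanillin
Product: 7 3-methoxy-4-(methoxymethoxy)benzaldehyde
Conditions: MOMCl (1.5 equiv), i-Pr2NEt (2 equiv), CH2Cl2, 0 °C to rt
Reagents that add atoms: chloromethyl methyl ether, COCCl
Why: MOM protection of the single phenol by O-alkylation is routine and matches the protection of ring A, so all three phenols can be released together at the end.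

**Step 6**
Reactants: 7 3-methoxy-4-(methoxymethoxy)benzaldehyde
Product: 9 3-methoxy-4-(methoxymethoxy)phenol, via 3-methoxy-4-(methoxymethoxy)phenyl formate 8 (not isolated)
Conditions: mCPBA (1.3 equiv), CH2Cl2, rt; wash with aqueous Na2S2O3 and NaHCO3; then K2CO3 (0.2 equiv), MeOH, rt
Reagents that add atoms: 3-chloroperoxybenzoic acid, OOC(=O)c1cccc(Cl)c1
Why: In this Dakin-type Baeyer–Villiger oxidation the electron-rich p-alkoxyaryl group migrates in preference to hydrogen, and the resulting aryl formate is methanolysed under mild base that leaves the MOM acetal intact.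

**Step 7**
Reactants: 9 3-methoxy-4-(methoxymethoxy)phenol
Product: 10 3-methoxy-4-(methoxymethoxy)phenyl trifluoromethanesulfonate
Conditions: PhNTf2 (1.1 equiv), Et3N (1.5 equiv), DMAP (cat.), CH2Cl2, rt
Reagents that add atoms: N-phenylbis(trifluoromethanesulfonimide), O=S(=O)(N(c1ccccc1)S(=O)(=O)C(F)(F)F)C(F)(F)F
Why: O-Triflation of a phenol with the mild triflimide reagent avoids free triflic acid and so should spare the acid-labile MOM ether.

**Step 8**
Reactants: 5 (E)-{[2-bromo-3-[3-methoxy-4,5-bis(methoxymethoxy)phenyl]prop-2-en-1-yl]oxy}(tert-butyl)dimethylsilane; 11 vinylboronic acid pinacol ester; 10 3-methoxy-4-(methoxymethoxy)phenyl trifluoromethanesulfonate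
Product: 14 2-{(2S,3Z)-3-[(tert-butyldimethylsilyloxy)methyl]-4-[3-methoxy-4,5-bis(methoxymethoxy)phenyl]-1-[3-methoxy-4-(methoxymethoxy)phenyl]but-3-en-2-yl}-4,4,5,5-tetramethyl-1,3,2-dioxaborolane, via alkenyllithium 12 (not isolated), via lithium alkenyl(vinyl)pinacolatoborate 13 (not isolated)
Conditions: t-BuLi (2.0 equiv), Et2O, −78 °C; 11 (1.0 equiv), −78 °C to rt; exchange solvent to THF; Pd(OAc)2 (3 mol %), (Rp,Rp)-MandyPhos ligand 1,1′-bis[bis(3,5-dimethylphenyl)phosphino]-2,2′-bis[α-(dimethylamino)benzyl]ferrocene (3.6 mol %), 10 (1.1 equiv), CF3SO3K (2 equiv), THF, 60 °C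
Reagents that add atoms: none
Why: Oxidative addition of triflate 10 to zerovalent palladium (formed in situ from Pd(OAc)2) gives a cationic aryl complex of divalent palladium that binds the unsubstituted vinyl group of borate 13; this π-activation triggers a 1,2-metalate shift in which the trisubstituted alkenyl group moves from boron to the boron-bearing carbon anti to palladium (C3–C4 bond), and C–C reductive elimination then joins the outer carbon to ring B (C7–aryl bond). The closest known reaction type is the enantioselective palladium-catalysed conjunctive cross-coupling of bis(alkenyl) pinacol borates with aryl triflates, which gives α-branched allylic boronates. No ring is formed. The one new stereocenter, C4, is controlled by the chiral MandyPhos ligand, which selects the enantiotopic face of the bound vinyl group, while the alkenyl group migrates with its geometry intact so that ring A stays cis to C2. The step needs activation of the vinyl group and not of the alkenyl group, and a metalate shift and not direct transfer of an organic group from boron to palladium. The first should follow from the steric difference between an unsubstituted and a trisubstituted alkene, the second from the triflate electrophile, the wide-bite-angle bisphosphine and the removal of bromide as KBr by CF3SO3K, which keep a coordination site on palladium free for the alkene.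

**Step 9**
Reactants: 14 2-{(2S,3Z)-3-[(tert-butyldimethylsilyloxy)methyl]-4-[3-methoxy-4,5-bis(methoxymethoxy)phenyl]-1-[3-methoxy-4-(methoxymethoxy)phenyl]but-3-en-2-yl}-4,4,5,5-tetramethyl-1,3,2-dioxaborolane
Product: 17 (2S,3Z)-3-[(tert-butyldimethylsilyloxy)methyl]-4-[3-methoxy-4,5-bis(methoxymethoxy)phenyl]-2-[3-methoxy-4-(methoxymethoxy)benzyl]but-3-en-1-ol, via lithium chloromethyl borate 15 (not isolated), via homologated primary boronate 16 (not isolated)
Conditions: BrCH2Cl (3 equiv), n-BuLi (2.5 equiv, added last), THF, −78 °C to rt; then NaOH (3 M aq), H2O2 (30 %), 0 °C to rt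
Reagents that add atoms: bromochloromethane, ClCBr; hydrogen peroxide, OO
Why: In this Matteson homologation the (chloromethyl)lithium made in situ is captured by boron at −78 °C and the C4 group shifts to CH2 with retention on warming, after the excess carbenoid has decayed, so one carbon (C5) is inserted and basic peroxide then converts C5–B to C5–OH without touching C4.

**Step 10**
Reactants: 17 (2S,3Z)-3-[(tert-butyldimethylsilyloxy)methyl]-4-[3-methoxy-4,5-bis(methoxymethoxy)phenyl]-2-[3-methoxy-4-(methoxymethoxy)benzyl]but-3-en-1-ol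
Product: 18 (2Z,3S)-2-[3-methoxy-4,5-bis(methoxymethoxy)benzylidene]-3-[3-methoxy-4-(methoxymethoxy)benzyl]butane-1,4-diol
Conditions: Bu4NF (1.2 equiv), THF, 0 °C to rt
Reagents that add atoms: none
Why: Fluoride desilylation of the primary TBS ether is selective and leaves the MOM ethers, the alkene and C4 unchanged.

**Step 11**
Reactants: 18 (2Z,3S)-2-[3-methoxy-4,5-bis(methoxymethoxy)benzylidene]-3-[3-methoxy-4-(methoxymethoxy)benzyl]butane-1,4-diol
Product: 21 (3Z,4S)-3-[3-methoxy-4,5-bis(methoxymethoxy)benzylidene]-4-[3-methoxy-4-(methoxymethoxy)benzyl]dihydrofuran-2(3H)-one, via hydroxy enal 19 (not isolated), via lactol 20 (not isolated)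
Conditions: activated MnO2 (excess), CH2Cl2, rt, protected from light
Reagents that add atoms: none
Why: In this oxidative lactonisation of a 2-alkylidene-1,4-diol, MnO2 oxidises only the cinnamyl-type C2 alcohol, the enal is trapped at once by the C5 hydroxyl (5-exo-trig addition to the aldehyde) and the allylic lactol is oxidised on to the lactone, so C2 becomes the carbonyl and neither C4 nor the alkene geometry is disturbed.

**Step 12**
Reactants: 21 (3Z,4S)-3-[3-methoxy-4,5-bis(methoxymethoxy)benzylidene]-4-[3-methoxy-4-(methoxymethoxy)benzyl]dihydrofuran-2(3H)-one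
Product: 22 (3Z,4S)-3-(3,4-dihydroxy-5-methoxybenzylidene)-4-(4-hydroxy-3-methoxybenzyl)dihydrofuran-2(3H)-one (CNP0306014.1)
Conditions: HCl (1 M in MeOH), 0 °C to rt, in the dark
Reagents that add atoms: none
Why: Acid-catalysed acetal exchange with methanol removes the three phenolic MOM groups under conditions mild enough that the lactone, the C4 center and the Z alkene should persist.

**Compound list**
1 | 5-hydroxyvanillin (3,4-dihydroxy-5-methoxybenzaldehyde) | COc1cc(C=O)cc(O)c1O | starting material
2 | 3-methoxy-4,5-bis(methoxymethoxy)benzaldehyde | COCOc1cc(C=O)cc(OC)c1OCOC | intermediate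
3 | methyl (E)-2-bromo-3-[3-methoxy-4,5-bis(methoxymethoxy)phenyl]prop-2-enoate | Br/C(C(=O)OC)=C/c1cc(OC)c(OCOC)c(OCOC)c1 | intermediate
4 | (E)-2-bromo-3-[3-methoxy-4,5-bis(methoxymethoxy)phenyl]prop-2-en-1-ol | Br/C(CO)=C/c1cc(OC)c(OCOC)c(OCOC)c1 | intermediate
5 | (E)-{[2-bromo-3-[3-methoxy-4,5-bis(methoxymethoxy)phenyl]prop-2-en-1-yl]oxy}(tert-butyl)dimethylsilane | Br/C(CO[Si](C)(C)C(C)(C)C)=C/c1cc(OC)c(OCOC)c(OCOC)c1 | intermediate
6 | vanillin | COc1cc(C=O)ccc1O | starting material
7 | 3-methoxy-4-(methoxymethoxy)benzaldehyde | COCOc1ccc(C=O)cc1OC | intermediate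
8 | 3-methoxy-4-(methoxymethoxy)phenyl formate (not isolated) | COCOc1ccc(OC=O)cc1OC | intermediate
9 | 3-methoxy-4-(methoxymethoxy)phenol | COCOc1ccc(O)cc1OC | intermediate
10 | 3-methoxy-4-(methoxymethoxy)phenyl trifluoromethanesulfonate | COCOc1ccc(OS(=O)(=O)C(F)(F)F)cc1OC | intermediate
11 | vinylboronic acid pinacol ester | C=CB1OC(C)(C)C(C)(C)O1 | starting material
12 | (Z)-{3-(tert-butyldimethylsilyloxy)-1-[3-methoxy-4,5-bis(methoxymethoxy)phenyl]prop-1-en-2-yl}lithium, lithium trans to ring A (not isolated) | [Li]/C(CO[Si](C)(C)C(C)(C)C)=C/c1cc(OC)c(OCOC)c(OCOC)c1 | intermediate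
13 | lithium {(Z)-3-(tert-butyldimethylsilyloxy)-1-[3-methoxy-4,5-bis(methoxymethoxy)phenyl]prop-1-en-2-yl}(vinyl)(pinacolato)borate (not isolated) | [Li+].C=C[B-]1(/C(CO[Si](C)(C)C(C)(C)C)=C/c2cc(OC)c(OCOC)c(OCOC)c2)OC(C)(C)C(C)(C)O1 | intermediate
14 | 2-{(2S,3Z)-3-[(tert-butyldimethylsilyloxy)methyl]-4-[3-methoxy-4,5-bis(methoxymethoxy)phenyl]-1-[3-methoxy-4-(methoxymethoxy)phenyl]but-3-en-2-yl}-4,4,5,5-tetramethyl-1,3,2-dioxaborolane | COc1cc(C[C@@H](/C(CO[Si](C)(C)C(C)(C)C)=C/c2cc(OCOC)c(OCOC)c(OC)c2)B2OC(C)(C)C(C)(C)O2)ccc1OCOC | intermediate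
15 | lithium (chloromethyl) borate of 14, chloromethyl on boron (not isolated) | [Li+].COc1cc(C[C@@H](/C(CO[Si](C)(C)C(C)(C)C)=C/c2cc(OCOC)c(OCOC)c(OC)c2)[B-]2(CCl)OC(C)(C)C(C)(C)O2)ccc1OCOC | intermediate
16 | 2-{(2S,3Z)-3-[(tert-butyldimethylsilyloxy)methyl]-4-[3-methoxy-4,5-bis(methoxymethoxy)phenyl]-2-[3-methoxy-4-(methoxymethoxy)benzyl]but-3-en-1-yl}-4,4,5,5-tetramethyl-1,3,2-dioxaborolane (not isolated) | COc1cc(C[C@@H](/C(CO[Si](C)(C)C(C)(C)C)=C/c2cc(OCOC)c(OCOC)c(OC)c2)CB2OC(C)(C)C(C)(C)O2)ccc1OCOC | intermediate
17 | (2S,3Z)-3-[(tert-butyldimethylsilyloxy)methyl]-4-[3-methoxy-4,5-bis(methoxymethoxy)phenyl]-2-[3-methoxy-4-(methoxymethoxy)benzyl]but-3-en-1-ol | COc1cc(C[C@@H](/C(CO[Si](C)(C)C(C)(C)C)=C/c2cc(OCOC)c(OCOC)c(OC)c2)CO)ccc1OCOC | intermediate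
18 | (2Z,3S)-2-[3-methoxy-4,5-bis(methoxymethoxy)benzylidene]-3-[3-methoxy-4-(methoxymethoxy)benzyl]butane-1,4-diol | COc1cc(C[C@@H](/C(CO)=C/c2cc(OCOC)c(OCOC)c(OC)c2)CO)ccc1OCOC | intermediate
19 | (2Z)-2-{(2S)-1-hydroxy-3-[3-methoxy-4-(methoxymethoxy)phenyl]propan-2-yl}-3-[3-methoxy-4,5-bis(methoxymethoxy)phenyl]prop-2-enal (not isolated) | COc1cc(C[C@@H](/C(C=O)=C/c2cc(OCOC)c(OCOC)c(OC)c2)CO)ccc1OCOC | intermediate
20 | (3Z,4S)-3-[3-methoxy-4,5-bis(methoxymethoxy)benzylidene]-4-[3-methoxy-4-(methoxymethoxy)benzyl]tetrahydrofuran-2-ol, both anomers (not isolated) | COc1cc(C[C@@H]2COC(O)/C2=C\c2cc(OCOC)c(OCOC)c(OC)c2)ccc1OCOC | intermediate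
21 | (3Z,4S)-3-[3-methoxy-4,5-bis(methoxymethoxy)benzylidene]-4-[3-methoxy-4-(methoxymethoxy)benzyl]dihydrofuran-2(3H)-one | COc1cc(C[C@@H]2COC(=O)/C2=C\c2cc(OCOC)c(OCOC)c(OC)c2)ccc1OCOC | intermediate
22 | (3Z,4S)-3-(3,4-dihydroxy-5-methoxybenzylidene)-4-(4-hydroxy-3-methoxybenzyl)dihydrofuran-2(3H)-one | COc1cc(C[C@@H]2COC(=O)/C2=C\c2cc(O)c(O)c(OC)c2)ccc1O | target

**Step count**
Total: 12 steps. Longest linear sequence: 9 steps (steps 1–4 and 8–12); the ring B branch (steps 5–7) joins at step 8.

**Steps most likely to fail**

Step 8. The catalytic cycle may stall through bromide left from the Br–Li exchange occupying the palladium site. The alkenyllithium may also degrade before it is captured by boron (silyl migration from oxygen to carbon, loss of geometry). The fallback builds the same borate with the roles of the partners reversed and without any alkenyllithium. It sets out from 5: Miyaura borylation (B2pin2, PdCl2(PPh3)2, PPh3, KOPh, toluene, 50 °C) should give, with retention of geometry, the isolable (Z)-alkenyl pinacol boronate F1, which is purified free of halide. Addition of halide-free vinyllithium F2 (from Sn(CH=CH2)4 and n-BuLi in pentane, collected as a solid) to F1 in THF at −78 °C gives borate 13. The route is rejoined at 13, which is coupled with 10 as in step 8, now without CF3SO3K.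

Step 9. Capture of the short-lived (chloromethyl)lithium by the congested allylic boron may be too slow, so that unchanged 14 is carried into the peroxide step and oxidised at C4. The fallback sets out from 14 and uses a carbenoid that is stable for hours at −78 °C, so that borate formation can be driven to completion before the shift is triggered. Methyl 2,4,6-triisopropylbenzoate is deprotonated (s-BuLi, TMEDA, Et2O, −78 °C) to the lithiated benzoate F3, which adds to 14 to give the borate F4. Warming to reflux in Et2O, with MgBr2 if needed, expels the benzoate with 1,2-shift of the C4 group. The route is rejoined at 16, which is oxidised as in step 9.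

Step 12. The acid may promote Z-to-E isomerisation of the exocyclic alkene through the protonated lactone, whose positive charge is stabilised by the para oxygen of ring A. The fallback corrects the geometry after deprotection in place of protecting it during deprotection. It sets out from 21: the MOM groups are removed under whatever acid strength is needed, and any (3E,4S) isomer F5 is accepted. The mixture is irradiated (about 350 nm, degassed MeCN), since benzylidene lactones of this type photoisomerise to mixtures rich in the Z isomer. 22 is separated by chromatography and recovered F5 is irradiated again, so the route is rejoined at 22.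

**Further compounds**
F1 | step 8 | (Z)-tert-butyl{[3-[3-methoxy-4,5-bis(methoxymethoxy)phenyl]-2-(4,4,5,5-tetramethyl-1,3,2-dioxaborolan-2-yl)prop-2-en-1-yl]oxy}dimethylsilane | CC1(C)OB(/C(CO[Si](C)(C)C(C)(C)C)=C/c2cc(OC)c(OCOC)c(OCOC)c2)OC1(C)C
F2 | step 8 | vinyllithium | [Li]C=C
F3 | step 9 | [(2,4,6-triisopropylbenzoyl)oxy]methyllithium | [Li]COC(=O)c1c(C(C)C)cc(C(C)C)cc1C(C)C
F4 | step 9 | lithium borate from 14 and F3, (2,4,6-triisopropylbenzoyloxy)methyl on boron | [Li+].COc1cc(C[C@@H](/C(CO[Si](C)(C)C(C)(C)C)=C/c2cc(OCOC)c(OCOC)c(OC)c2)[B-]2(COC(=O)c3c(C(C)C)cc(C(C)C)cc3C(C)C)OC(C)(C)C(C)(C)O2)ccc1OCOC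
F5 | step 12 | (3E,4S)-3-(3,4-dihydroxy-5-methoxybenzylidene)-4-(4-hydroxy-3-methoxybenzyl)dihydrofuran-2(3H)-one | COc1cc(C[C@@H]2COC(=O)/C2=C/c2cc(O)c(O)c(OC)c2)ccc1O
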